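**Retrosynthetic overview**

1. The target is taken back through acetylation, desilylation and a selenoxide elimination to a silyl-protected spiro-cyclohexenone that carries both methoxy groups and the ring carbonyl.
2. Key disconnection: the six-membered dienone ring is made from a four-membered ring. A spiro 3'-methoxycyclobutenone takes up 1-methoxyvinyllithium; 1,2-addition, 4π ring opening and 6π ring closure expand the ring by two carbons and form the bond between the spiro carbon C1' and the new ring CH2 (C6', later a dienone CH).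
3. Enabling feature: in the 2,6-dimethoxycyclohexa-2,5-dienone ring the carbonyl C4' lies para to the fully substituted spiro carbon C1' (C5 of the benzo[7]annulene), and the arms C2'H=C3'(OMe) and C6'H=C5'(OMe) are identical. The ring is therefore a cyclobutenone (C1', C2', C3', C4'=O) plus one MeO–C=CH2 unit, and a spiro carbon without hydrogen cannot aromatise.
4. The cyclobutenone comes from a [2+2] cycloaddition of methoxyketene with the exocyclic enol ether of a benzosuberone. The seven-membered ring comes from a Parham cyclisation of an aryl bromide onto a Weinreb amide. The stereotriad comes from a δ-lactone (crotylboration, acrylate ring-closing metathesis, anti cuprate addition).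
5. Ring order: arene (bought) → δ-lactone (temporary) → seven-membered carbocycle → cyclobutenone (temporary) → cyclohexadienone.

Key step: step 10

Remark: (R)-TRIP is assumed to be the catalyst enantiomer that delivers the (1R,2S)-homoallylic alcohol; otherwise its mirror image is used.
Remark: centres that are erased later (enol ether geometry, the spiro carbon of the small-ring intermediates, the ring CH carbons of the cyclobutanone, the selenium-bearing carbon) are carried as mixtures and left unspecified in the SMILES.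

**Route**

Step 1
Reactants: 1 2-bromo-3,4,5-trimethoxybenzaldehyde
Product: 2 (1R,2S)-1-(2-bromo-3,4,5-trimethoxyphenyl)-2-methylbut-3-en-1-ol
Conditions: (Z)-crotylB(pin), (R)-TRIP (5 mol %), toluene, −30 °C; aqueous work-up
Reagents that add atoms: (Z)-crotylboronic acid pinacol ester, C/C=C\CB1OC(C)(C)C(C)(C)O1
Why: Chiral phosphoric acid-catalysed crotylboration through a closed chair transition state, in which the (Z)-crotyl geometry gives the syn relationship and the catalyst selects the aldehyde face, so both new stereocentres (1R and 2S, later C9 and C8 of the benzo[7]annulene) are set here.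

Step 2
Reactants: 2 (1R,2S)-homoallylic alcohol
Product: 3 (1R,2S)-1-(2-bromo-3,4,5-trimethoxyphenyl)-2-methylbut-3-en-1-yl prop-2-enoate
Conditions: acryloyl chloride, Et3N, DMAP (cat.), CH2Cl2, 0 °C
Reagents that add atoms: acryloyl chloride, C=CC(Cl)=O
Why: Standard O-acylation of the secondary benzylic alcohol (nucleophilic catalysis by DMAP) installs the second alkene for ring closure without touching the stereocentres.

Step 3
Reactants: 3 acrylate ester
Product: 4 (5S,6R)-6-(2-bromo-3,4,5-trimethoxyphenyl)-5-methyl-5,6-dihydro-2H-pyran-2-one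
Conditions: second-generation Grubbs catalyst RuCl2(=CHPh)(H2IMes)(PCy3) (5 mol %), CH2Cl2, 40 °C
Reagents that add atoms: none
Why: Ring-closing metathesis of the acrylate with the terminal alkene closes the unsaturated δ-lactone and holds the aryl and methyl groups cis on a ring that can direct the next addition.

Step 4
Reactants: 4 unsaturated δ-lactone
Product: 5 (4R,5S,6R)-6-(2-bromo-3,4,5-trimethoxyphenyl)-4,5-dimethyltetrahydro-2H-pyran-2-one
Conditions: Me2CuLi (from CuI and MeLi), Et2O, −78 → −20 °C; aq. NH4Cl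
Reagents that add atoms: lithium dimethylcuprate, [Li+].C[Cu-]C
Why: Conjugate addition of the cuprate to the dihydropyranone should occur anti to the adjacent C5 methyl group (and to the cis C6 aryl group), which sets the new C4 stereocentre (R) trans to the C5 methyl.

Step 5
Reactants: 5 saturated δ-lactone
Product: 6 (3R,4S,5R)-5-(2-bromo-3,4,5-trimethoxyphenyl)-5-hydroxy-N-methoxy-N,3,4-trimethylpentanamide
Conditions: MeNH(OMe)·HCl, iPrMgCl, THF, −15 → 0 °C
Reagents that add atoms: N,O-dimethylhydroxylamine hydrochloride, CNOC.Cl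
Why: Aminolysis of the lactone by the magnesium amide of N,O-dimethylhydroxylamine gives the Weinreb amide and frees the benzylic hydroxyl, with no stereocentre touched.

Step 6
Reactants: 6 hydroxy Weinreb amide
Product: 7 (3R,4S,5R)-5-(2-bromo-3,4,5-trimethoxyphenyl)-5-[(tert-butyldimethylsilyl)oxy]-N-methoxy-N,3,4-trimethylpentanamide
Conditions: TBSOTf, 2,6-lutidine, CH2Cl2, −78 → 0 °C
Reagents that add atoms: tert-butyldimethylsilyl trifluoromethanesulfonate, CC(C)(C)[Si](C)(C)OS(=O)(=O)C(F)(F)F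
Why: Silylation of the secondary alcohol (silyl triflate, hindered base) prevents relactonisation and protects the benzylic oxygen through the organolithium steps.

Step 7
Reactants: 7 silyl-protected bromoaryl Weinreb amide
Product: 8 (7R,8S,9R)-9-[(tert-butyldimethylsilyl)oxy]-2,3,4-trimethoxy-7,8-dimethyl-6,7,8,9-tetrahydro-5H-benzo[7]annulen-5-one
Conditions: t-BuLi (2.2 equiv), THF, −78 °C; aq. NH4Cl
Reagents that add atoms: none
Why: Parham cyclisation, in which bromine–lithium exchange outruns attack on the amide and the aryllithium then acylates itself on the tethered Weinreb amide, whose chelated tetrahedral intermediate stops at the ketone and so closes the seven-membered ring.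

Step 8
Reactants: 8 benzosuberone
Product: 9 tert-butyl{[(7R,8S,9R)-2,3,4-trimethoxy-5-(methoxymethylidene)-7,8-dimethyl-6,7,8,9-tetrahydro-5H-benzo[7]annulen-9-yl]oxy}dimethylsilane (E/Z mixture)
Conditions: Ph3P(CH2OMe)Cl, KOtBu, THF, 0 → 45 °C
Reagents that add atoms: (methoxymethyl)triphenylphosphonium chloride, COC[P+](c1ccccc1)(c1ccccc1)c1ccccc1.[Cl-]
Why: Wittig methoxymethylenation turns the ketone carbon into the fully substituted, nucleophilic β-carbon of an exocyclic enol ether, and the ketone has no α-stereocentre that could epimerise.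

Step 9
Reactants: 9 exocyclic enol ether
Product: 11 (7R,8S,9R)-9-[(tert-butyldimethylsilyl)oxy]-2,3,3',4-tetramethoxy-7,8-dimethyl-6,7,8,9-tetrahydrospiro[benzo[7]annulene-5,1'-cyclobut[2]en]-4'-one (spiro epimers), via dimethoxycyclobutanone cycloadduct 10 (not isolated)
Conditions: MeOCH2COCl (slow addition), Et3N, CH2Cl2, 40 °C; then DBU, 0 → 23 °C
Reagents that add atoms: methoxyacetyl chloride, COCC(Cl)=O
Why: Ketene–enol ether [2+2] cycloaddition (methoxyketene made in situ by dehydrochlorination) joins the ketene carbonyl carbon to the nucleophilic β-carbon of the enol ether, which places the spiro carbon next to the cyclobutanone carbonyl, and E1cB loss of methanol from the 3-alkoxycyclobutanone then gives the cyclobutenone; the four-ring stereocentres are mixtures that are erased later.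

Step 10
Reactants: 11 spiro 3'-methoxycyclobutenone
Product: 15 (7R,8S,9R)-9-[(tert-butyldimethylsilyl)oxy]-2,3,3',4,5'-pentamethoxy-7,8-dimethyl-5'-(phenylselanyl)-6,7,8,9-tetrahydrospiro[benzo[7]annulene-5,1'-cyclohex[2]en]-4'-one (epimer mixture), via cyclobutenolate adduct 12 (not isolated), via trienolate 13 (not isolated), via cyclohexadienolate 14 (not isolated)
Conditions: CH2=C(OMe)Li (from methyl vinyl ether and t-BuLi, THF, −65 → 0 °C), THF, −78 → 23 °C; then PhSeCl, −78 °C
Reagents that add atoms: 1-methoxyvinyllithium, [Li]C(=C)OC; phenylselanyl chloride, Cl[Se]c1ccccc1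
Why: 1-Methoxyvinyllithium adds 1,2 to the strained cyclobutenone carbonyl, and the resulting 4'-alkenylcyclobutenolate 12 undergoes alkoxide-accelerated conrotatory 4π opening of the C4'–C1' bond with the oxido group rotating outward, which turns the methoxyvinyl group inward and gives the (Z)-trienolate 13. Disrotatory 6π electrocyclisation of 13 then forms the bond between the spiro carbon and the CH2 terminus of the vinyl unit and closes the six-membered ring, so the four-membered ring is expanded by two carbons and the quaternary spiro carbon, the ring carbonyl and both methoxy-bearing carbons are in place at once. The closest known reaction type is the 4π-opening/6π-closure ring expansion of 1-alkenylcyclobut-2-en-1-ols and their alkoxides, as in squarate cascades and in the conversion of 4,4-disubstituted cyclobutenones into six-membered rings. The cross-conjugated enolate 14 is then selenenylated on carbon by PhSeCl. No stereocentre of the target is created: the spiro carbon becomes non-stereogenic in the symmetric dienone, and the selenium-bearing carbon, formed without control, is erased in step 11. The step needs carbonyl rather than conjugate addition and inward rotation of the alkenyl group; the first is secured by the hard organolithium, by the α-methoxy group that deactivates the β-carbon and by the absence of any enolisable hydrogen in 11, the second by the outward preference of the alkoxide.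

Step 11
Reactants: 15 α-phenylselanyl ketone
Product: 17 (7R,8S,9R)-9-[(tert-butyldimethylsilyl)oxy]-2,3,3',4,5'-pentamethoxy-7,8-dimethyl-6,7,8,9-tetrahydrospiro[benzo[7]annulene-5,1'-cyclohexa[2,5]dien]-4'-one, via selenoxide 16 (not isolated)
Conditions: 30% H2O2, pyridine, CH2Cl2, 0 → 23 °C
Reagents that add atoms: none
Why: Oxidation to the selenoxide and syn-elimination towards the only β-hydrogens (C6'H2) should introduce the second ring double bond and give the cross-conjugated dienone, and the C5' stereocentre disappears.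

Step 12
Reactants: 17 silyl-protected spirodienone
Product: 18 (7R,8S,9R)-9-hydroxy-2,3,3',4,5'-pentamethoxy-7,8-dimethyl-6,7,8,9-tetrahydrospiro[benzo[7]annulene-5,1'-cyclohexa[2,5]dien]-4'-one
Conditions: TBAF, AcOH, THF, 0 → 23 °C
Reagents that add atoms: none
Why: Fluoride-mediated desilylation buffered with acetic acid frees the benzylic alcohol without exposing the dienone to a basic alkoxide or to acid that could ionise the p-methoxybenzylic position.

Step 13
Reactants: 18 spirodienone alcohol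
Product: 19 (7R,8S,9R)-2,3,3',4,5'-pentamethoxy-7,8-dimethyl-4'-oxo-6,7,8,9-tetrahydrospiro[benzo[7]annulene-5,1'-cyclohexa[2,5]dien]-9-yl acetate (CNP0143674.1)
Conditions: Ac2O, pyridine, DMAP (cat.), CH2Cl2, 23 °C
Reagents that add atoms: acetic anhydride, CC(=O)OC(C)=O
Why: Standard acetylation (nucleophilic catalysis) of the secondary alcohol with retention at C9 gives the target.

**Compound list**

1 | 2-bromo-3,4,5-trimethoxybenzaldehyde | O=Cc1cc(OC)c(OC)c(OC)c1Br | starting material
2 | (1R,2S)-1-(2-bromo-3,4,5-trimethoxyphenyl)-2-methylbut-3-en-1-ol | C=C[C@H](C)[C@@H](O)c1cc(OC)c(OC)c(OC)c1Br | intermediate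
3 | (1R,2S)-1-(2-bromo-3,4,5-trimethoxyphenyl)-2-methylbut-3-en-1-yl prop-2-enoate | C=C[C@H](C)[C@@H](OC(=O)C=C)c1cc(OC)c(OC)c(OC)c1Br | intermediate
4 | (5S,6R)-6-(2-bromo-3,4,5-trimethoxyphenyl)-5-methyl-5,6-dihydro-2H-pyran-2-one | O=C1C=C[C@H](C)[C@H](c2cc(OC)c(OC)c(OC)c2Br)O1 | intermediate
5 | (4R,5S,6R)-6-(2-bromo-3,4,5-trimethoxyphenyl)-4,5-dimethyltetrahydro-2H-pyran-2-one | O=C1C[C@@H](C)[C@H](C)[C@H](c2cc(OC)c(OC)c(OC)c2Br)O1 | intermediate
6 | (3R,4S,5R)-5-(2-bromo-3,4,5-trimethoxyphenyl)-5-hydroxy-N-methoxy-N,3,4-trimethylpentanamide | CON(C)C(=O)C[C@@H](C)[C@H](C)[C@@H](O)c1cc(OC)c(OC)c(OC)c1Br | intermediate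
7 | (3R,4S,5R)-5-(2-bromo-3,4,5-trimethoxyphenyl)-5-[(tert-butyldimethylsilyl)oxy]-N-methoxy-N,3,4-trimethylpentanamide | CON(C)C(=O)C[C@@H](C)[C@H](C)[C@@H](O[Si](C)(C)C(C)(C)C)c1cc(OC)c(OC)c(OC)c1Br | intermediate
8 | (7R,8S,9R)-9-[(tert-butyldimethylsilyl)oxy]-2,3,4-trimethoxy-7,8-dimethyl-6,7,8,9-tetrahydro-5H-benzo[7]annulen-5-one | O=C1C[C@@H](C)[C@H](C)[C@@H](O[Si](C)(C)C(C)(C)C)c2cc(OC)c(OC)c(OC)c12 | intermediate
9 | tert-butyl{[(7R,8S,9R)-2,3,4-trimethoxy-5-(methoxymethylidene)-7,8-dimethyl-6,7,8,9-tetrahydro-5H-benzo[7]annulen-9-yl]oxy}dimethylsilane (E/Z mixture) | COC=C1C[C@@H](C)[C@H](C)[C@@H](O[Si](C)(C)C(C)(C)C)c2cc(OC)c(OC)c(OC)c12 | intermediate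
10 | (7R,8S,9R)-9-[(tert-butyldimethylsilyl)oxy]-2,2',3,3',4-pentamethoxy-7,8-dimethyl-6,7,8,9-tetrahydrospiro[benzo[7]annulene-5,1'-cyclobutan]-4'-one (diastereomer mixture) | COC1C(OC)C2(C1=O)C[C@@H](C)[C@H](C)[C@@H](O[Si](C)(C)C(C)(C)C)c1cc(OC)c(OC)c(OC)c12 | intermediate
11 | (7R,8S,9R)-9-[(tert-butyldimethylsilyl)oxy]-2,3,3',4-tetramethoxy-7,8-dimethyl-6,7,8,9-tetrahydrospiro[benzo[7]annulene-5,1'-cyclobut[2]en]-4'-one (spiro epimers) | COC1=CC2(C1=O)C[C@@H](C)[C@H](C)[C@@H](O[Si](C)(C)C(C)(C)C)c1cc(OC)c(OC)c(OC)c12 | intermediate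
12 | lithium (7R,8S,9R)-9-[(tert-butyldimethylsilyl)oxy]-2,3,3',4-tetramethoxy-4'-(1-methoxyethenyl)-7,8-dimethyl-6,7,8,9-tetrahydrospiro[benzo[7]annulene-5,1'-cyclobut[2]en]-4'-olate | C=C(OC)C1(O[Li])C(OC)=CC12C[C@@H](C)[C@H](C)[C@@H](O[Si](C)(C)C(C)(C)C)c1cc(OC)c(OC)c(OC)c12 | intermediate
13 | lithium (3Z)-5-{(7R,8S,9R)-9-[(tert-butyldimethylsilyl)oxy]-2,3,4-trimethoxy-7,8-dimethyl-6,7,8,9-tetrahydro-5H-benzo[7]annulen-5-ylidene}-2,4-dimethoxypenta-1,3-dien-3-olate | C=C(OC)/C(O[Li])=C(OC)\C=C1C[C@@H](C)[C@H](C)[C@@H](O[Si](C)(C)C(C)(C)C)c2cc(OC)c(OC)c(OC)c12 | intermediate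
14 | lithium (7R,8S,9R)-9-[(tert-butyldimethylsilyl)oxy]-2,3,3',4,5'-pentamethoxy-7,8-dimethyl-6,7,8,9-tetrahydrospiro[benzo[7]annulene-5,1'-cyclohexa[2,4]dien]-4'-olate | COC1=C(O[Li])C(OC)=CC2(C1)C[C@@H](C)[C@H](C)[C@@H](O[Si](C)(C)C(C)(C)C)c1cc(OC)c(OC)c(OC)c12 | intermediate
15 | (7R,8S,9R)-9-[(tert-butyldimethylsilyl)oxy]-2,3,3',4,5'-pentamethoxy-7,8-dimethyl-5'-(phenylselanyl)-6,7,8,9-tetrahydrospiro[benzo[7]annulene-5,1'-cyclohex[2]en]-4'-one (epimer mixture) | COC1=CC2(CC(OC)([Se]c3ccccc3)C1=O)C[C@@H](C)[C@H](C)[C@@H](O[Si](C)(C)C(C)(C)C)c1cc(OC)c(OC)c(OC)c12 | intermediate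
16 | (7R,8S,9R)-9-[(tert-butyldimethylsilyl)oxy]-2,3,3',4,5'-pentamethoxy-7,8-dimethyl-5'-(phenylseleninyl)-6,7,8,9-tetrahydrospiro[benzo[7]annulene-5,1'-cyclohex[2]en]-4'-one | COC1=CC2(CC(OC)([Se](=O)c3ccccc3)C1=O)C[C@@H](C)[C@H](C)[C@@H](O[Si](C)(C)C(C)(C)C)c1cc(OC)c(OC)c(OC)c12 | intermediate
17 | (7R,8S,9R)-9-[(tert-butyldimethylsilyl)oxy]-2,3,3',4,5'-pentamethoxy-7,8-dimethyl-6,7,8,9-tetrahydrospiro[benzo[7]annulene-5,1'-cyclohexa[2,5]dien]-4'-one | COC1=CC2(C=C(OC)C1=O)C[C@@H](C)[C@H](C)[C@@H](O[Si](C)(C)C(C)(C)C)c1cc(OC)c(OC)c(OC)c12 | intermediate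
18 | (7R,8S,9R)-9-hydroxy-2,3,3',4,5'-pentamethoxy-7,8-dimethyl-6,7,8,9-tetrahydrospiro[benzo[7]annulene-5,1'-cyclohexa[2,5]dien]-4'-one | COC1=CC2(C=C(OC)C1=O)C[C@@H](C)[C@H](C)[C@@H](O)c1cc(OC)c(OC)c(OC)c12 | intermediate
19 | (7R,8S,9R)-2,3,3',4,5'-pentamethoxy-7,8-dimethyl-4'-oxo-6,7,8,9-tetrahydrospiro[benzo[7]annulene-5,1'-cyclohexa[2,5]dien]-9-yl acetate | COC1=CC2(C=C(OC)C1=O)C[C@@H](C)[C@H](C)[C@@H](OC(C)=O)c1cc(OC)c(OC)c(OC)c12 | target

**Step count and risk**

Total step count: 13. Longest linear sequence: 13 steps (1 → 19).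

Steps most likely to fail:

Step 10. The 6π closure has to form a bond to a fully substituted terminus next to an ortho-methoxy aryl group. If it is slow, the trienolate may be diverted by proton transfer or a 1,5-hydrogen shift to acyclic dienones, and conjugate addition to the cyclobutenone could compete with carbonyl addition. The fallback gives up the pericyclic closure; it sets out from 9 and returns at 17. Hydrolysis of 9 with aqueous oxalic acid in THF should give (7R,8S,9R)-9-[(tert-butyldimethylsilyl)oxy]-2,3,4-trimethoxy-7,8-dimethyl-6,7,8,9-tetrahydro-5H-benzo[7]annulene-5-carbaldehyde F1. Robinson annulation of F1 with but-3-en-2-one (KOH cat., MeOH, then heat) should give the spiro[benzo[7]annulene-5,1'-cyclohex[2]en]-4'-one F2; here the quaternary carbon comes from an intermolecular Michael addition and the ring closes by aldol condensation. Dehydrogenation with IBX (DMSO, 70 °C) should give the spiro[benzo[7]annulene-5,1'-cyclohexa[2,5]dien]-4'-one F3. I2/pyridine should iodinate both α-positions to the 3',5'-diiodo dienone F4. CuI/1,10-phenanthroline/Cs2CO3 in MeOH should exchange both iodides for methoxide and give 17.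

Step 9. Dimerisation of methoxyketene may outrun its cycloaddition to the hindered trisubstituted enol ether. The fallback raises the nucleophilicity of the alkene partner; it sets out from 9 and returns at 11. Hydrolysis of 9 (aqueous oxalic acid, THF) should give the benzo[7]annulene-5-carbaldehyde F5. Condensation with pyrrolidine (toluene, 4 Å sieves) should give 1-{[(7R,8S,9R)-9-[(tert-butyldimethylsilyl)oxy]-2,3,4-trimethoxy-7,8-dimethyl-6,7,8,9-tetrahydro-5H-benzo[7]annulen-5-ylidene]methyl}pyrrolidine F6, an enamine without a β-hydrogen. Enamine–ketene cycloaddition with methoxyacetyl chloride/Et3N should give the 3'-methoxy-2'-(pyrrolidin-1-yl)spiro[benzo[7]annulene-5,1'-cyclobutan]-4'-one F7. Quaternisation with MeI should give the N-methylpyrrolidinium iodide F8, and DBU should then effect Hofmann-type β-elimination to 11.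

Step 7. After bromine–lithium exchange, enolisation of the amide or intermolecular attack may compete with the seven-membered ring closure. The fallback closes the ring by carbopalladation instead of acylation; it sets out from 7 and returns at 9, bypassing ketone 8. Reduction of 7 with iBu2AlH (THF, −78 °C) should give (3R,4S,5R)-5-(2-bromo-3,4,5-trimethoxyphenyl)-5-[(tert-butyldimethylsilyl)oxy]-3,4-dimethylpentanal F9. Wittig methoxymethylenation (Ph3P(CH2OMe)Cl, KOtBu) should give tert-butyl{[(1R,2S,3R)-1-(2-bromo-3,4,5-trimethoxyphenyl)-6-methoxy-2,3-dimethylhex-5-en-1-yl]oxy}dimethylsilane F10. An intramolecular 7-exo-trig Heck reaction (Pd(OAc)2, PPh3, Et3N, MeCN, 80 °C), with β-hydride elimination from the new ring CH, should give the exocyclic enol ether 9.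

**Further compounds**

F1 | step 10 | (7R,8S,9R)-9-[(tert-butyldimethylsilyl)oxy]-2,3,4-trimethoxy-7,8-dimethyl-6,7,8,9-tetrahydro-5H-benzo[7]annulene-5-carbaldehyde (C5 epimers) | O=CC1C[C@@H](C)[C@H](C)[C@@H](O[Si](C)(C)C(C)(C)C)c2cc(OC)c(OC)c(OC)c12
F2 | step 10 | (7R,8S,9R)-9-[(tert-butyldimethylsilyl)oxy]-2,3,4-trimethoxy-7,8-dimethyl-6,7,8,9-tetrahydrospiro[benzo[7]annulene-5,1'-cyclohex[2]en]-4'-one | O=C1C=CC2(CC1)C[C@@H](C)[C@H](C)[C@@H](O[Si](C)(C)C(C)(C)C)c1cc(OC)c(OC)c(OC)c12
F3 | step 10 | (7R,8S,9R)-9-[(tert-butyldimethylsilyl)oxy]-2,3,4-trimethoxy-7,8-dimethyl-6,7,8,9-tetrahydrospiro[benzo[7]annulene-5,1'-cyclohexa[2,5]dien]-4'-one | O=C1C=CC2(C=C1)C[C@@H](C)[C@H](C)[C@@H](O[Si](C)(C)C(C)(C)C)c1cc(OC)c(OC)c(OC)c12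
F4 | step 10 | (7R,8S,9R)-9-[(tert-butyldimethylsilyl)oxy]-3',5'-diiodo-2,3,4-trimethoxy-7,8-dimethyl-6,7,8,9-tetrahydrospiro[benzo[7]annulene-5,1'-cyclohexa[2,5]dien]-4'-one | O=C1C(I)=CC2(C=C1I)C[C@@H](C)[C@H](C)[C@@H](O[Si](C)(C)C(C)(C)C)c1cc(OC)c(OC)c(OC)c12
F5 | step 9 | (7R,8S,9R)-9-[(tert-butyldimethylsilyl)oxy]-2,3,4-trimethoxy-7,8-dimethyl-6,7,8,9-tetrahydro-5H-benzo[7]annulene-5-carbaldehyde (C5 epimers) | O=CC1C[C@@H](C)[C@H](C)[C@@H](O[Si](C)(C)C(C)(C)C)c2cc(OC)c(OC)c(OC)c12
F6 | step 9 | 1-{[(7R,8S,9R)-9-[(tert-butyldimethylsilyl)oxy]-2,3,4-trimethoxy-7,8-dimethyl-6,7,8,9-tetrahydro-5H-benzo[7]annulen-5-ylidene]methyl}pyrrolidine | C1CCN(C1)C=C1C[C@@H](C)[C@H](C)[C@@H](O[Si](C)(C)C(C)(C)C)c2cc(OC)c(OC)c(OC)c12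
F7 | step 9 | (7R,8S,9R)-9-[(tert-butyldimethylsilyl)oxy]-2,3,3',4-tetramethoxy-7,8-dimethyl-2'-(pyrrolidin-1-yl)-6,7,8,9-tetrahydrospiro[benzo[7]annulene-5,1'-cyclobutan]-4'-one (diastereomer mixture) | COC1C(N2CCCC2)C2(C1=O)C[C@@H](C)[C@H](C)[C@@H](O[Si](C)(C)C(C)(C)C)c1cc(OC)c(OC)c(OC)c12
F8 | step 9 | 1-{(7R,8S,9R)-9-[(tert-butyldimethylsilyl)oxy]-2,3,3',4-tetramethoxy-7,8-dimethyl-4'-oxo-6,7,8,9-tetrahydrospiro[benzo[7]annulene-5,1'-cyclobutan]-2'-yl}-1-methylpyrrolidin-1-ium iodide | COC1C([N+]2(C)CCCC2)C2(C1=O)C[C@@H](C)[C@H](C)[C@@H](O[Si](C)(C)C(C)(C)C)c1cc(OC)c(OC)c(OC)c12.[I-]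
F9 | step 7 | (3R,4S,5R)-5-(2-bromo-3,4,5-trimethoxyphenyl)-5-[(tert-butyldimethylsilyl)oxy]-3,4-dimethylpentanal | O=CC[C@@H](C)[C@H](C)[C@@H](O[Si](C)(C)C(C)(C)C)c1cc(OC)c(OC)c(OC)c1Br
F10 | step 7 | tert-butyl{[(1R,2S,3R)-1-(2-bromo-3,4,5-trimethoxyphenyl)-6-methoxy-2,3-dimethylhex-5-en-1-yl]oxy}dimethylsilane (E/Z mixture) | COC=CC[C@@H](C)[C@H](C)[C@@H](O[Si](C)(C)C(C)(C)C)c1cc(OC)c(OC)c(OC)c1Br
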